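The whole carbon skeleton is benzoic acid: the cis-disposed oxygens on C1 (tertiary carbinol carrying the exocyclic C7H2O) and C6 (benzoate-bearing carbon) of the cyclohexene ring are recognised as an ipso,ortho arene cis-dihydrodiol. One enzymatic dihydroxylation dearomatises sodium benzoate, creates the quaternary C1 and C6 in a single absolute configuration and leaves a C2–C5 diene; its precursor is simply the flat arene. Singlet oxygen then bridges C2 and C5 anti to a C1/C6 acetonide, the peroxide masks both oxygens during the acetonide-to-benzoate exchange, and C2 is finally inverted twice (C1–C2 epoxide closure, HCl opening) to put chlorine cis to C5-OH.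

Key step: step 1

Remark on numbering: target numbering is used throughout (C1 quaternary carbinol carbon bearing C7H2O, C2 the later CHCl carbon, C3=C4, C5 the CHOH carbon, C6 the CHOBz carbon); β is the ring face of the C1 and C6 oxygens, α is the opposite face, on which C7 sits.
Assumption: the whole-cell catalyst (a diol-dehydrogenase-deficient benzoate-oxidising strain) is treated as an available reagent; every skeletal carbon comes from commercial benzoic acid.

Step 1
Reactants: 1 benzoic acid
Product: 2 (1S,2R)-1,2-dihydroxycyclohexa-3,5-diene-1-carboxylic acid (cis-diol)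
Conditions: NaOH (to sodium benzoate); Ralstonia eutropha B9 whole cells, fructose, mineral salts medium, air, pH 7, 30 °C; cell-free broth brought to pH 3 with HCl at 0–4 °C, EtOAc extraction
Reagents that add atoms: dioxygen, O=O
Why: The Rieske non-haem iron benzoate 1,2-dioxygenase of the cells activates O2 (electrons from NADH, recycled by fructose metabolism) and transfers both oxygen atoms to the same face of the ipso and ortho carbons of bound benzoate; because the strain lacks the cis-diol dehydrogenase, the dihydrodiol is excreted instead of being decarboxylated to catechol. The closest known reaction type is whole-cell arene cis-dihydroxylation with blocked dioxygenase mutants, and benzoate is the native substrate of this enzyme. No ring is closed: the existing six-membered ring is only dearomatised. Both new stereocentres (the tertiary carbinol carbon and the neighbouring CHOH) are fixed by the active site, which anchors the carboxylate and so presents one enantiotopic ipso,ortho edge and one face to the iron-bound oxygen, giving the cis (1S,2R) diol. The step needs ipso,ortho rather than ortho,meta regioselectivity and a single absolute sense, both secured by carboxylate recognition in the enzyme pocket, and acid-induced rearomatisation is avoided by isolating cold at pH 3.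

Step 2
Reactants: 2 (1S,2R)-1,2-dihydroxycyclohexa-3,5-diene-1-carboxylic acid
Product: 4 methyl ester acetonide of the diene diol, via acetonide acid 3 (not isolated)
Conditions: 2,2-dimethoxypropane, TsOH (cat.), acetone, 0 °C to rt; then K2CO3, MeI, DMF, rt; product stored cold
Reagents that add atoms: 2,2-dimethoxypropane, COC(C)(C)OC; iodomethane, CI
Why: Acid-catalysed transketalisation ties the cis-diol into a five-membered isopropylidene acetal faster than the weakly acidic medium can dehydrate the dienediol, and the potassium carboxylate formed on adding K2CO3 is then O-methylated by SN2 on iodomethane (carboxylate alkylation), no stereocentre being touched.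

Step 3
Reactants: 4 methyl ester acetonide of the diene diol
Product: 5 diene acetonide carbinol (C7H2OH on C1)
Conditions: LiAlH4, THF, 0 °C; careful aqueous quench at 0 °C
Reagents that add atoms: none
Why: Hydride reduction of an ester to the primary alcohol; the ester sits on the sp3 carbon C1 and is not conjugated with the diene, so only the carbonyl is reduced and the acetal is inert to hydride.

Step 4
Reactants: 5 diene acetonide carbinol; 6 benzoyl chloride
Product: 7 diene acetonide C7-benzoate
Conditions: pyridine, DMAP (cat.), CH2Cl2, 0 °C
Reagents that add atoms: benzoyl chloride, O=C(Cl)c1ccccc1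
Why: DMAP-catalysed O-acylation of the unhindered primary alcohol installs the C7 benzoate of the target and removes the only free hydroxyl before the oxidation.

Step 5
Reactants: 7 diene acetonide C7-benzoate
Product: 8 endoperoxide acetonide (O–O bridge C2 to C5 on the α face)
Conditions: O2, tetraphenylporphyrin (cat.), visible light, CH2Cl2, −20 °C
Reagents that add atoms: dioxygen, O=O
Why: Photosensitised singlet oxygen adds to the s-cis C2–C5 diene in a concerted suprafacial [4+2] cycloaddition (photooxygenation), and because the cis-fused dioxolane with its oxygen lone pairs shields the β face, both new C–O bonds at C2 and C5 form on the α face, cis to each other and trans to the C1/C6 oxygens.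

Step 6
Reactants: 8 endoperoxide acetonide
Product: 9 endoperoxide diol (free tertiary C1-OH and secondary C6-OH)
Conditions: TFA/H2O (4:1), 0 °C, short contact; cold evaporation with toluene
Reagents that add atoms: none
Why: Acid-catalysed acetal hydrolysis proceeds through the acetal carbon, so C1 and C6 keep their configuration, while the dialkyl peroxide and the benzoate are not cleaved by cold aqueous TFA and keep C2–O and C5–O masked.

Step 7
Reactants: 9 endoperoxide diol; 6 benzoyl chloride
Product: 10 endoperoxide dibenzoate (C6-OBz, C1-OH free)
Conditions: BzCl (1.1 equiv), pyridine, CH2Cl2, 0 °C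
Reagents that add atoms: benzoyl chloride, O=C(Cl)c1ccccc1
Why: Chemoselective acylation, since only the secondary C6-OH reacts under these mild conditions while the tertiary C1-OH next to a quaternary centre does not, and pyridine is too weak a base to trigger a Kornblum–DeLaMare fragmentation of the peroxide.

Step 8
Reactants: 10 endoperoxide dibenzoate
Product: 11 triol dibenzoate (cis-1,4-diol, C2-OH and C5-OH both α)
Conditions: thiourea, MeOH, rt
Reagents that add atoms: none
Why: Thiourea reduces the O–O bond by attack of sulfur on oxygen (endoperoxide to cis-1,4-diol reduction) without breaking a C–O bond, so both hydroxyls emerge with retention on the α face and the alkene and esters are untouched.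

Step 9
Reactants: 11 triol dibenzoate
Product: 12 C5-O-triethylsilyl ether
Conditions: TESCl (1.05 equiv), imidazole, CH2Cl2, −40 °C
Reagents that add atoms: chlorotriethylsilane, CC[Si](Cl)(CC)CC
Why: Sterically controlled monosilylation, because C5-OH is an ordinary secondary allylic alcohol whereas C2-OH is neopentyl-like (next to the fully substituted C1 and cis to the CH2OBz arm) and C1-OH is tertiary.

Step 10
Reactants: 12 C5-O-triethylsilyl ether
Product: 14 C5-O-TES C1–C2 epoxide (oxirane on the β face), via C2 mesylate 13 (not isolated)
Conditions: Ms2O, Et3N, CH2Cl2, −20 °C; then DBU, 0 °C to rt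
Reagents that add atoms: none
Why: Sulfonylation of the remaining secondary hydroxyl with chloride-free Ms2O (so no allylic chloride can form) is followed by a base-induced intramolecular Williamson displacement in which the β C1 alkoxide attacks C2 anti to the α mesylate in the diaxial half-chair, closing the oxirane with inversion at C2.

Step 11
Reactants: 14 C5-O-TES C1–C2 epoxide
Product: 15 epoxy alcohol (free C5-OH)
Conditions: Et3N·3HF, THF, 0 °C to rt
Reagents that add atoms: none
Why: Fluoride-mediated Si–O cleavage with the nearly neutral amine–HF complex removes the TES ether without opening the vinyl epoxide or moving the benzoates.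

Step 12
Reactants: 15 epoxy alcohol
Product: 16 target chlorohydrin, [(1R,2R,5S,6R)-6-(benzoyloxy)-2-chloro-1,5-dihydroxycyclohex-3-en-1-yl]methyl benzoate
Conditions: HCl (1 M in Et2O, slight excess), CH2Cl2, −40 to 0 °C
Reagents that add atoms: hydrogen chloride, Cl
Why: Acid-promoted nucleophilic opening of the vinyl epoxide, in which protonation weakens the allylic C2–O bond and chloride attacks C2 from the α face anti to the oxirane oxygen (the acyloxy-flanked, fully substituted C1 being deactivated), so this second inversion places Cl cis to C5-OH and trans to the liberated tertiary C1-OH.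

Compound list
1 | benzoic acid | OC(=O)c1ccccc1 | starting material
2 | (1S,2R)-1,2-dihydroxycyclohexa-3,5-diene-1-carboxylic acid (cis-diol; route numbering: C1-OH and C6-OH β, CO2H α) | OC(=O)[C@]1(O)C=CC=C[C@H]1O | intermediate
3 | acetonide acid: 2 with C1-O and C6-O bridged by CMe2 (cis-fused dioxolane on the β face), formed in the flask | OC(=O)[C@]12C=CC=C[C@H]1OC(C)(C)O2 | intermediate
4 | methyl ester acetonide of the diene diol (methyl ester of 3) | COC(=O)[C@]12C=CC=C[C@H]1OC(C)(C)O2 | intermediate
5 | diene acetonide carbinol (ester of 4 reduced to C7H2OH, α on C1) | OC[C@]12C=CC=C[C@H]1OC(C)(C)O2 | intermediate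
6 | benzoyl chloride | O=C(Cl)c1ccccc1 | starting material
7 | diene acetonide C7-benzoate | O=C(OC[C@]12C=CC=C[C@H]1OC(C)(C)O2)c1ccccc1 | intermediate
8 | endoperoxide acetonide: O–O bridge from C2 to C5 on the α face, C3=C4 alkene, acetonide on C1-O/C6-O (β), C7H2OBz on C1 | O=C(OC[C@]12[C@H]3C=C[C@H](OO3)[C@H]1OC(C)(C)O2)c1ccccc1 | intermediate
9 | endoperoxide diol: as 8 with free C1-OH (tertiary) and C6-OH, both β | O=C(OC[C@]1(O)[C@H]2C=C[C@H](OO2)[C@H]1O)c1ccccc1 | intermediate
10 | endoperoxide dibenzoate: 9 with C6-O-benzoate, C1-OH free | O=C(OC[C@]1(O)[C@H]2C=C[C@H](OO2)[C@H]1OC(=O)c1ccccc1)c1ccccc1 | intermediate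
11 | triol dibenzoate: C1-OH β, C2-OH α, C5-OH α, C6-OBz β, C7-OBz, C3=C4 | O=C(OC[C@]1(O)[C@H](O)C=C[C@H](O)[C@H]1OC(=O)c1ccccc1)c1ccccc1 | intermediate
12 | C5-O-triethylsilyl ether of 11 | O=C(OC[C@]1(O)[C@H](O)C=C[C@H](O[Si](CC)(CC)CC)[C@H]1OC(=O)c1ccccc1)c1ccccc1 | intermediate
13 | C2-O-mesylate of 12 (mesylate α), formed in the flask | O=C(OC[C@]1(O)[C@H](OS(C)(=O)=O)C=C[C@H](O[Si](CC)(CC)CC)[C@H]1OC(=O)c1ccccc1)c1ccccc1 | intermediate
14 | C5-O-TES C1–C2 epoxide: oxirane on the β face, C5-OTES α, C6-OBz β | O=C(OC[C@]12O[C@H]1C=C[C@H](O[Si](CC)(CC)CC)[C@H]2OC(=O)c1ccccc1)c1ccccc1 | intermediate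
15 | epoxy alcohol: 14 with free C5-OH | O=C(OC[C@]12O[C@H]1C=C[C@H](O)[C@H]2OC(=O)c1ccccc1)c1ccccc1 | intermediate
16 | [(1R,2R,5S,6R)-6-(benzoyloxy)-2-chloro-1,5-dihydroxycyclohex-3-en-1-yl]methyl benzoate (C1-OH and C6-OBz β, C2-Cl and C5-OH α) | O=C(OC[C@]1(O)[C@H](Cl)C=C[C@H](O)[C@H]1OC(=O)c1ccccc1)c1ccccc1 | target

Total step count: 12.
Longest linear sequence: 12 steps from benzoic acid (benzoyl chloride is bought and used twice).

Steps most likely to fail

Step 9. The risk is poor site discrimination between the two secondary allylic hydroxyls, with silylation at C2-O or at both positions. The fallback drops the protecting group and lets the vicinal C1/C2 diol select itself. Setting out from triol 11, a dibutylstannylene acetal (Bu2SnO, toluene, reflux) should form only across the C1-O/C2-O pair and direct TsCl to the secondary oxygen, giving the C2 tosylate F1. DBU then closes the oxirane with inversion at C2 and delivers epoxy alcohol 15 directly, where the route is rejoined, so that steps 9 to 11 are replaced.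

Step 6. The risk is acid-induced degradation of the peroxide bridge, or acyl migration, before the acetal is fully hydrolysed. The fallback removes the peroxide before the acid step. Setting out from 8, thiourea reduction should give the cis-1,4-diol acetonide F2, and both allylic hydroxyls are esterified with levulinic acid (DCC, DMAP) to the bis-levulinate acetonide F3. Aqueous TFA then cleaves the acetal with no peroxide present to give the bis-levulinate diol F4, and BzCl/pyridine acylates the secondary C6-OH to the bis-levulinate dibenzoate F5. Hydrazine acetate cleaves only the two γ-keto esters and returns triol dibenzoate 11, where the route is rejoined.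

Step 12. The risk is loss of regio- and stereocontrol through an allyl-cation-like opening under strong acid: attack at C4 with allylic transposition, syn opening, or participation of the C7 benzoate. The fallback moves the C–Cl bond formation to the silyl-protected stage and runs it as a buffered SN2 process. Setting out from 14, LiCl/AcOH in THF should open the oxirane at C2 with inversion to give the C5-O-TES chlorohydrin F6. Et3N·3HF then removes the silyl ether and gives the target 16, where the route is rejoined.

Further compounds
F1 | step 9 | C2-O-tosylate of triol dibenzoate 11 | O=C(OC[C@]1(O)[C@H](OS(=O)(=O)c2ccc(C)cc2)C=C[C@H](O)[C@H]1OC(=O)c1ccccc1)c1ccccc1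
F2 | step 6 | cis-1,4-diol acetonide (C2-OH and C5-OH α, acetonide on C1-O/C6-O, C7-OBz) | O=C(OC[C@]12[C@H](O)C=C[C@H](O)[C@H]1OC(C)(C)O2)c1ccccc1
F3 | step 6 | bis-levulinate acetonide | O=C(OC[C@]12[C@H](OC(=O)CCC(C)=O)C=C[C@H](OC(=O)CCC(C)=O)[C@H]1OC(C)(C)O2)c1ccccc1
F4 | step 6 | bis-levulinate diol (C1-OH and C6-OH free) | O=C(OC[C@]1(O)[C@H](OC(=O)CCC(C)=O)C=C[C@H](OC(=O)CCC(C)=O)[C@H]1O)c1ccccc1
F5 | step 6 | bis-levulinate dibenzoate | O=C(OC[C@]1(O)[C@H](OC(=O)CCC(C)=O)C=C[C@H](OC(=O)CCC(C)=O)[C@H]1OC(=O)c1ccccc1)c1ccccc1
F6 | step 12 | C5-O-TES chlorohydrin | O=C(OC[C@]1(O)[C@H](Cl)C=C[C@H](O[Si](CC)(CC)CC)[C@H]1OC(=O)c1ccccc1)c1ccccc1
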